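**Retrosynthetic overview**
1. Target 15 ⇒ carbinol 12: one operation removes the dimethyl ketal and runs an SNi′ 1,3-transposition, so the C5′–Cl centre and the E exocyclic alkene both come from the single carbinol centre C11.
2. 12 ⇒ hydroxy aldehyde 7 + iodoenone 10 by a chelation-controlled CrCl2/NiCl2 coupling; ring C is bought as cyclopent-4-ene-1,3-dione 8.
3. 7 ⇒ bicyclic keto ester 5 by equatorial methyl addition at C8 and ester-to-aldehyde reduction.
4. 5 ⇒ acyclic keto ester 4 by an enantioselective proton-initiated bicyclization (key step, rings A and B close together, the β-keto ester enol is the terminator); 4 ⇒ 1 + 2.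
5. Ring order: A and B in one operation (step 2); ring C is carried in intact and only functionalised.

Atom labels: drimane numbering for the decalin (C4 gem-dimethyl, C5, C8 carbinol, C9, C10 angular methyl, C11 exocyclic CH); C1′ ylidene carbon, C2′ enol carbon, C3′ CH, C4′ C=O, C5′ CHCl.

Assumption: the target is read as drawn, i.e. (1R,2S,4aS,8aS)-decalin (8-OH on the same face as the C10 methyl and the C9 side chain), E alkene (decalin cis to C2′), 5′R chloride; the free 1,3-dione is taken to rest in the drawn enol tautomer.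

**Route**

Step 1
Reactants: 1 methyl acetoacetate; 2 geranyl bromide
Product: 4 methyl (6E)-7,11-dimethyl-3-oxododeca-6,10-dienoate, via acetoacetate dianion 3 (not isolated)
Conditions: NaH, THF, 0 °C; n-BuLi, 0 °C; then 2, 0 °C → rt; aq. HCl
Reagents that add atoms: none
Why: Weiler dianion alkylation: the second deprotonation gives the far more nucleophilic terminal carbanion, which displaces the allylic bromide by SN2 at C4 of the acetoacetate only and leaves the E alkene untouched.

Step 2
Reactants: 4 methyl (6E)-7,11-dimethyl-3-oxododeca-6,10-dienoate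
Product: 5 methyl (1R,4aS,8aS)-5,5,8a-trimethyl-2-oxodecahydronaphthalene-1-carboxylate
Conditions: (R)-2-[(2-fluorophenyl)methoxy]-2′-hydroxy-1,1′-binaphthyl (1.2 equiv), SnCl4 (2.2 equiv), CH2Cl2, −78 °C, 3 d; H2O; recrystallisation
Reagents that add atoms: none
Why: Proposed new method: the SnCl4-acidified phenol of the chiral binaphthol ether (a Lewis-acid-assisted chiral Brønsted acid) should protonate the terminal alkene of the chair–chair folded chain on one enantioface, C5=C10 then closes ring A and the SnCl4-chelated enol of the β-keto ester traps the C10 cation through C9 to close ring B, so the E alkene gives the trans ring fusion (5S,10S) with the ester equatorial (9R), and I expect but have not verified that the R ligand gives this series; the closest known reaction types are the enantioselective proton-initiated polyene cyclization of geranyl and farnesyl arenes with such acids and the racemic SnCl4 cyclization of this same keto ester.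

Step 3
Reactants: 5 methyl (1R,4aS,8aS)-5,5,8a-trimethyl-2-oxodecahydronaphthalene-1-carboxylate
Product: 6 methyl (1R,2S,4aS,8aS)-2-hydroxy-2,5,5,8a-tetramethyldecahydronaphthalene-1-carboxylate
Conditions: MeLi, CeCl3 (3 equiv each), THF, −78 °C; then 5, −78 → −40 °C; H2O
Reagents that add atoms: methyllithium, [Li]C
Why: Organocerium 1,2-addition: weakly basic MeCeCl2 adds to the hindered, enolisable keto ester carbonyl instead of deprotonating C9, and it enters on the equatorial (α) trajectory because the axial β face is blocked by the syn-axial C10 methyl, which makes the new methyl equatorial and the hydroxyl axial (8S).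

Step 4
Reactants: 6 methyl (1R,2S,4aS,8aS)-2-hydroxy-2,5,5,8a-tetramethyldecahydronaphthalene-1-carboxylate
Product: 7 (1R,2S,4aS,8aS)-2-hydroxy-2,5,5,8a-tetramethyldecahydronaphthalene-1-carbaldehyde
Conditions: i-Bu2AlH (2.5 equiv), CH2Cl2, −78 °C; MeOH, then aq. KNaC4H4O6; used crude at once
Reagents that add atoms: none
Why: Partial ester reduction: the aluminium alkoxide of the neighbouring tertiary hydroxyl chelates the tetrahedral aluminate of this neopentyl-type ester so that it survives at −78 °C and releases the aldehyde only on work-up, with no stereocentre touched.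

Step 5
Reactants: 8 cyclopent-4-ene-1,3-dione
Product: 9 4,4-dimethoxycyclopent-2-en-1-one
Conditions: HC(OMe)3 (1.1 equiv), MeOH, p-TsOH·H2O (2 mol%), 0 °C → rt; Et3N
Reagents that add atoms: trimethyl orthoformate, COC(OC)OC
Why: Acid-catalysed ketalisation: after the first carbonyl is ketalised the other is a conjugated enone of much lower electrophilicity, and loss of methanol to an enol ether is blocked because it would create a cyclopentadienone, so the reaction stops at the mono-ketal.

Step 6
Reactants: 9 4,4-dimethoxycyclopent-2-en-1-one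
Product: 10 2-iodo-4,4-dimethoxycyclopent-2-en-1-one
Conditions: I2 (1.5 equiv), pyridine/CH2Cl2 (1:1), 0 °C → rt
Reagents that add atoms: iodine, II
Why: Johnson α-iodination of an enone: pyridine adds in conjugate fashion, the enolate is iodinated and E1cB loss of pyridine gives the 2-iodoenone, the basic medium leaving the ketal intact.

Step 7
Reactants: 7 (1R,2S,4aS,8aS)-2-hydroxy-2,5,5,8a-tetramethyldecahydronaphthalene-1-carbaldehyde; 10 2-iodo-4,4-dimethoxycyclopent-2-en-1-one
Product: 12 2-{(R)-hydroxy[(1S,2S,4aS,8aS)-2-hydroxy-2,5,5,8a-tetramethyldecahydronaphthalen-1-yl]methyl}-4,4-dimethoxycyclopent-2-en-1-one, via alkenylchromium dichloride 11 (not isolated)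
Conditions: CrCl2 (4 equiv), NiCl2 (2 mol%), DMF, rt, 16 h; H2O
Reagents that add atoms: none
Why: Nozaki–Hiyama–Kishi coupling: NiCl2-catalysed activation of the C–I bond and transmetallation give 11, which adds only to the aldehyde, and the chromium alkoxide of the free 8-OH ties the aldehyde oxygen into a Cram chelate so that attack comes from the face of H9, anti to quaternary C10, giving the 11R carbinol.

Step 8
Reactants: 12 2-{(R)-hydroxy[(1S,2S,4aS,8aS)-2-hydroxy-2,5,5,8a-tetramethyldecahydronaphthalen-1-yl]methyl}-4,4-dimethoxycyclopent-2-en-1-one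
Product: 15 (4E,5R)-5-chloro-3-hydroxy-4-{[(1R,2S,4aS,8aS)-2-hydroxy-2,5,5,8a-tetramethyldecahydronaphthalen-1-yl]methylidene}cyclopent-2-en-1-one, via allylic chlorosulfite 13 (not isolated), via chloro ketal 14 (not isolated)
Conditions: SOCl2 (1.05 equiv), Et2O, −40 → 0 °C; then THF/H2O (4:1), rt
Reagents that add atoms: thionyl chloride, O=S(Cl)Cl; water, O
Why: SNi′ 1,3-transposition of the allylic chlorosulfite (the hindered axial 8-OH should not react at −40 °C) through a chair-like six-membered transition state with the decalinyl group pseudo-equatorial, the same control that makes Johnson–Claisen trisubstituted alkenes E: chlorine reaches C5′ on the face from which oxygen leaves, so 11R becomes 5′R and the decalin ends cis to C2′ (E), after which the HCl formed hydrolyses the ketal in wet THF to the 1,3-dione, which enolises to the drawn tautomer.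

**Compound list**
1 | methyl acetoacetate | CC(=O)CC(=O)OC | starting material
2 | geranyl bromide, (2E)-1-bromo-3,7-dimethylocta-2,6-diene | CC(C)=CCC/C(C)=C/CBr | starting material
3 | lithium sodium dienolate (dianion) of methyl acetoacetate | [Li+].[Na+].[O-]C(=C)C=C([O-])OC | intermediate
4 | methyl (6E)-7,11-dimethyl-3-oxododeca-6,10-dienoate | COC(=O)CC(=O)CC/C=C(\C)CCC=C(C)C | intermediate
5 | methyl (1R,4aS,8aS)-5,5,8a-trimethyl-2-oxodecahydronaphthalene-1-carboxylate (trans-decalin, equatorial ester) | CC1(C)CCC[C@]2(C)[C@@H](C(=O)OC)C(=O)CC[C@@H]12 | intermediate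
6 | methyl (1R,2S,4aS,8aS)-2-hydroxy-2,5,5,8a-tetramethyldecahydronaphthalene-1-carboxylate (axial OH syn to the angular methyl) | CC1(C)CCC[C@]2(C)[C@@H](C(=O)OC)[C@@](C)(O)CC[C@@H]12 | intermediate
7 | (1R,2S,4aS,8aS)-2-hydroxy-2,5,5,8a-tetramethyldecahydronaphthalene-1-carbaldehyde | CC1(C)CCC[C@]2(C)[C@@H](C=O)[C@@](C)(O)CC[C@@H]12 | intermediate
8 | cyclopent-4-ene-1,3-dione | O=C1CC(=O)C=C1 | starting material
9 | 4,4-dimethoxycyclopent-2-en-1-one | COC1(OC)CC(=O)C=C1 | intermediate
10 | 2-iodo-4,4-dimethoxycyclopent-2-en-1-one | COC1(OC)CC(=O)C(I)=C1 | intermediate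
11 | dichloro(3,3-dimethoxy-5-oxocyclopent-1-en-1-yl)chromium | COC1(OC)CC(=O)C([Cr](Cl)Cl)=C1 | intermediate
12 | 2-{(R)-hydroxy[(1S,2S,4aS,8aS)-2-hydroxy-2,5,5,8a-tetramethyldecahydronaphthalen-1-yl]methyl}-4,4-dimethoxycyclopent-2-en-1-one | CC1(C)CCC[C@]2(C)[C@@H]([C@@H](O)C3=CC(OC)(OC)CC3=O)[C@@](C)(O)CC[C@@H]12 | intermediate
13 | chlorosulfite of the 11R secondary hydroxyl of 12 | CC1(C)CCC[C@]2(C)[C@@H]([C@@H](OS(Cl)=O)C3=CC(OC)(OC)CC3=O)[C@@](C)(O)CC[C@@H]12 | intermediate
14 | (2E,3R)-3-chloro-2-{[(1R,2S,4aS,8aS)-2-hydroxy-2,5,5,8a-tetramethyldecahydronaphthalen-1-yl]methylidene}-4,4-dimethoxycyclopentan-1-one | CC1(C)CCC[C@]2(C)[C@@H](/C=C3\C(=O)CC(OC)(OC)[C@@H]3Cl)[C@@](C)(O)CC[C@@H]12 | intermediate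
15 | (4E,5R)-5-chloro-3-hydroxy-4-{[(1R,2S,4aS,8aS)-2-hydroxy-2,5,5,8a-tetramethyldecahydronaphthalen-1-yl]methylidene}cyclopent-2-en-1-one | CC1(C)CCC[C@]2(C)[C@@H](/C=C3\C(O)=CC(=O)[C@@H]3Cl)[C@@](C)(O)CC[C@@H]12 | target

**Step count and risks**
Total step count: 8. Longest linear sequence: 6 (steps 1, 2, 3, 4, 7, 8); steps 5 and 6 make the coupling partner.

Most likely to fail:

Step 2. The enantioselective variant is untested: the keto ester may sequester the tin, the ee may be low, or the carbonyl oxygen may terminate instead of C9. The fallback sets out from 4 and comes back at 5. Compound 4 is cyclised with SnCl4 alone in CH2Cl2 (the established racemic reaction) to the racemic keto ester F1. F1 is condensed with 1-phenylethanamine (one enantiomer, chosen so that the 4aS,8aS diastereomer is the less soluble; toluene, cat. AcOH, water removal) to the chelated enamino esters. The (4aS,8aS) enamino ester F2 is crystallised away from the (4aR,8aR) enamino ester F3. F2 is hydrolysed with aqueous oxalic acid in THF, which returns enantiopure 5 with the ester equatorial again.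

Step 7. Aldehyde 7 is hindered and can lose water or undergo retro-aldol cleavage, the α-iodoenone is an unusual chromium coupling partner, and chelation control at C11 may be incomplete. Since step 8 transfers C11 to C5′, any 11S epimer ends as the 5′ epimer. The fallback sets out from 12 (as its C11 epimer mixture) and comes back at 12. The allylic carbinol is oxidised with Dess–Martin periodinane (NaHCO3, CH2Cl2) to the keto enone F4. F4 is reduced with Me4NBH(OAc)3 in MeCN/AcOH at −30 °C. Boron bound to the 8-OH delivers hydride intramolecularly through a chair with the cyclopentenyl group equatorial (hydroxyl-directed 1,3-anti reduction), which gives 11R and leaves the ring enone alone.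

Step 8. Three things can go wrong: the chlorosulfite may close a cyclic sulfite with the 8-OH; a stepwise chloride addition–elimination would erode the chirality transfer and may give the other alkene geometry; and the acidic ketal hydrolysis may epimerise C5′. The fallback sets out from 7 and comes back at 15. Commercial (R)-4-[(tert-butyldimethylsilyl)oxy]cyclopent-2-en-1-one is iodinated (I2, pyridine) to the iodoenone F5. CrCl2/NiCl2 coupling with 7, through the alkenylchromium dichloride F6, gives the 11R carbinol F7. SOCl2 in Et2O takes F7 through its chlorosulfite F8 to the allylic chloride F9. In F9 the resident silyloxy group on the neighbouring carbon lies on the face opposite the incoming chlorine and so reinforces the 5′R outcome. HF·pyridine gives the chlorohydrin F10, and Dess–Martin oxidation of its secondary alcohol unveils the 1,3-dione, i.e. 15, under neutral conditions with no aqueous acid near the C–Cl centre.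

**Further compounds**
F1 | step 2 | racemic methyl (1R*,4aS*,8aS*)-5,5,8a-trimethyl-2-oxodecahydronaphthalene-1-carboxylate | CC1(C)CCC[C@]2(C)[C@@H](C(=O)OC)C(=O)CC[C@@H]12.CC1(C)CCC[C@@]2(C)[C@H](C(=O)OC)C(=O)CC[C@H]12
F2 | step 2 | methyl (4aS,8aS)-5,5,8a-trimethyl-2-[(1-phenylethyl)amino]-3,4,4a,5,6,7,8,8a-octahydronaphthalene-1-carboxylate (phenylethyl group drawn without its configuration, here and in F3) | CC1(C)CCC[C@]2(C)C(C(=O)OC)=C(NC(C)c3ccccc3)CC[C@@H]12
F3 | step 2 | methyl (4aR,8aR)-5,5,8a-trimethyl-2-[(1-phenylethyl)amino]-3,4,4a,5,6,7,8,8a-octahydronaphthalene-1-carboxylate | CC1(C)CCC[C@@]2(C)C(C(=O)OC)=C(NC(C)c3ccccc3)CC[C@H]12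
F4 | step 7 | 2-{[(1R,2S,4aS,8aS)-2-hydroxy-2,5,5,8a-tetramethyldecahydronaphthalen-1-yl]carbonyl}-4,4-dimethoxycyclopent-2-en-1-one | CC1(C)CCC[C@]2(C)[C@@H](C(=O)C3=CC(OC)(OC)CC3=O)[C@@](C)(O)CC[C@@H]12
F5 | step 8 | (4R)-4-[(tert-butyldimethylsilyl)oxy]-2-iodocyclopent-2-en-1-one | O=C1C[C@@H](O[Si](C)(C)C(C)(C)C)C=C1I
F6 | step 8 | dichloro{(3R)-3-[(tert-butyldimethylsilyl)oxy]-5-oxocyclopent-1-en-1-yl}chromium | O=C1C[C@@H](O[Si](C)(C)C(C)(C)C)C=C1[Cr](Cl)Cl
F7 | step 8 | (4R)-4-[(tert-butyldimethylsilyl)oxy]-2-{(R)-hydroxy[(1S,2S,4aS,8aS)-2-hydroxy-2,5,5,8a-tetramethyldecahydronaphthalen-1-yl]methyl}cyclopent-2-en-1-one | CC1(C)CCC[C@]2(C)[C@@H]([C@@H](O)C3=C[C@H](O[Si](C)(C)C(C)(C)C)CC3=O)[C@@](C)(O)CC[C@@H]12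
F8 | step 8 | chlorosulfite of the 11R secondary hydroxyl of F7 | CC1(C)CCC[C@]2(C)[C@@H]([C@@H](OS(Cl)=O)C3=C[C@H](O[Si](C)(C)C(C)(C)C)CC3=O)[C@@](C)(O)CC[C@@H]12
F9 | step 8 | (2E,3R,4R)-4-[(tert-butyldimethylsilyl)oxy]-3-chloro-2-{[(1R,2S,4aS,8aS)-2-hydroxy-2,5,5,8a-tetramethyldecahydronaphthalen-1-yl]methylidene}cyclopentan-1-one | CC1(C)CCC[C@]2(C)[C@@H](/C=C3\C(=O)C[C@@H](O[Si](C)(C)C(C)(C)C)[C@@H]3Cl)[C@@](C)(O)CC[C@@H]12
F10 | step 8 | (2E,3R,4R)-3-chloro-4-hydroxy-2-{[(1R,2S,4aS,8aS)-2-hydroxy-2,5,5,8a-tetramethyldecahydronaphthalen-1-yl]methylidene}cyclopentan-1-one | CC1(C)CCC[C@]2(C)[C@@H](/C=C3\C(=O)C[C@@H](O)[C@@H]3Cl)[C@@](C)(O)CC[C@@H]12
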